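At 20.0 h, the last reading of the eta flask, 21.3 % of the Z and D is read as J and E. The task is to carry that forward to 2.0 d.

in all of them: Z 0.010 M; D 0.010 M; Q 0.20 mM

| charge | X | G | remark | time |
|---|---|---|---|---|
| eta | 0.025 M (fed, over 3.0 h) | 50 µM | the very flask that is asked about, followed so far; the fed solution adds 0.50 times the starting volume |  |
| zeta | 0.025 M (fed, over 3.0 h) | 100 µM | run made earlier; the fed solution adds 0.50 times the starting volume |  |
| flask | 0.0250 M (fed, over 3.0 h) | 50 µM | the fed solution adds 0.50 times the starting volume | 2.0 d |

| run | time / h | J / % | E / % |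
|---|---|---|---|
| eta | 1.00 | 0.6 | 1.5 |
| eta | 3.00 | 3.6 | 2.0 |
| eta | 5.00 | 4.6 | 4.4 |
| eta | 8.00 | 7.3 | 6.4 |
| eta | 12.0 | 8.7 | 7.1 |
| eta | 15.0 | 9.9 | 10.3 |
| eta | 20.0 | 10.8 | 10.5 |
| zeta | 2.50 | 4.5 | 3.1 |
| zeta | 4.00 | 6.0 | 5.9 |
| zeta | 6.00 | 7.5 | 6.8 |
| zeta | 10.0 | 9.3 | 8.3 |
| zeta | 15.0 | 11.7 | 11.3 |
| zeta | 20.0 | 12.5 | 11.3 |
| zeta | 30.0 | 13.8 | 13.7 |

(readings scatter by 0.5 percentage points)

- excess of J over E in the product at 1.0 h
- excess of J over E in the product at 2.0 d
- part of the Z and D charged together that has reacted at 2.0 d

- G is single-handed; Z and D are mirror images of each other, charged as a racemate, each of them at the stated concentration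
- charges are per starting volume, the dose included; the dosed solution carries all of it
- an excess is the difference of the two amounts in percent of their sum
- an excess is below zero if the other one leads

The useful measure is the exposure, the logarithm of what was charged over what is left of Z and D together. It grows steadily in a pseudo-first-order loss, whatever share has already gone. For eta it stands at 0.240 at 20.0 h.

The 21.3 % read at 20.0 h is taken as the lower bound for the reacted share of eta at 2.0 d, on the supposition that J and E do not turn back. The hourly gain of eta has been falling, from the first 5.00 h to the span from 12.0 h to 20.0 h. A straight line from that later span is therefore taken as the upper bound, reaching exposure 0.476, or 37.9 % reacted.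

To tighten this, suppose the rate falls as one over time, so each doubling of the clock adds a fixed exposure. Eta from 12.0 h to 20.0 h gives 0.0917 per doubling. Zeta, charged with 100 µM of G against the 50 µM of eta, gives 0.0808 over its longer span from 10.0 h to 30.0 h, and that figure is taken as an estimate. The exposure of the eta flask at 2.0 d is then 0.342, or 29.0 % reacted. This reckoning offers no figure for the excesses.

The forecast gives 3 %, 3 % and 29 %, its 29 % lying inside the bracket. It holds that “selectivity is weak and apparently constant”.

    J ⇌ E (k = 0.510 h⁻¹)
    X + G + D → G + E (k = 76000 M⁻² h⁻¹)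
    Z + Q ⇌ D + Q, rate k3*[Q]*[Z] forward; the back reaction follows from the equilibrium constant (k = 140 M⁻¹ h⁻¹)
    X + G + Z → G + J (k = 1.60 × 10⁵ M⁻² h⁻¹)
    2 G → L (k = 6600 M⁻¹ h⁻¹)

The flask gives an excess of 24.7 % at 1.0 h and 0.183 % at 2.0 d, where the forecast had 3 % at both. By their interconversion alone, J and E relax with a half-life of 0.680 h, short against 2.0 d. In the flask 28.3 % has reacted, an exposure of 0.333 against the 0.342 reckoned, with 77.4 % of X left. Both product steps carry X to the first power, so for the neighbouring flask with 0.10 M of X the exposure is reckoned as 4.00 times as large, all other charges held. That gives 1.37, or 74.5 % reacted. With 85.3 % of its X left at 2.0 d, that neighbouring flask gives 73.3 % reacted.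

The numbers in the tables come from a simulation for substances that don't exist.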